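## Retrosynthetic overview
1. C8–prenyl bond: flowerine ⇒ the 5-O-prenyl ether of (2S)-5-hydroxy-7,4'-dimethoxyflavanone by a tandem Claisen/Cope shift (O5 → C6 → C8). The ether comes from the flavanone and prenol.
2. Ring C (O1–C2 bond, sets C2): flavanone ⇒ 2',6'-dihydroxy-4,4'-dimethoxychalcone by a chalcone-isomerase-type enantioselective oxa-Michael closure.
3. Ring A (bond from the acyl-bearing carbon to a phenol carbon): chalcone ⇒ open-chain cinnamoyl tetraketide ester by a chalcone-synthase-type Claisen cyclisation and aromatisation. The chain is carried masked as a 6-(cinnamoylmethyl)-4-methoxy-2-pyrone.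
4. Chain: ketopyrone ⇒ 4-methoxy-6-methyl-2-pyrone (triketide unit that already holds the future 7-OMe) + methyl 4-methoxycinnamate (starter unit that brings ring B).
5. Order of rings: B bought, then A, then C; the prenyl group goes on last.

Assumption: the SMILES encodes the (2S)-flavanone, and the quinidine-derived thiourea is taken to deliver the phenoxide to the Si face of C-beta (checked by CD on 6; the quinine-derived pseudoenantiomer would give the mirror image).

## Route

Step 1
Reactants: 1 4-methoxy-6-methyl-2H-pyran-2-one; 2 methyl (E)-4-methoxycinnamate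
Product: 5 (E)-2',6'-dihydroxy-4,4'-dimethoxychalcone, via ketopyrone 3 (not isolated), via open-chain diketo ester 4 (not isolated)
Conditions: LiN(iPr)2 (2.2 equiv), THF, −78 °C; 2, −78 → 0 °C; then Mg(OMe)2 (4 equiv), MeOH (THF distilled off), reflux; ice-cold 1 M HCl
Reagents that add atoms: none
Why: Proposed new method: the vinylogous lithium enolate of 1 is C-acylated at its CH2 terminus by ester 2 (crossed Claisen condensation, the second equivalent of base storing 3 as its enolate), methoxide then opens the lactone to 4, whose (2E) enol-ether geometry inherited from the ring holds the ester beside the chain, and magnesium chelation of the 5,7-diketone blocks those carbonyls as electrophiles and makes chain C6 attack the ester in a chalcone-synthase-type intramolecular Claisen (Dieckmann-type) closure that is made irreversible by aromatisation of ring A and leaves the product as the ring-open chalconate until the cold acid quench; the closest known reaction types are the ester acylation of 6-methyl-2-pyrone carbanions and the Mg(OMe)2 rearrangement of 6-(2-oxoalkyl)-4-hydroxy-2-pyrones to acylphloroglucinols, joined here in one flask on a cinnamoyl chain, and no stereocentre is formed.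

Step 2
Reactants: 5 (E)-2',6'-dihydroxy-4,4'-dimethoxychalcone
Product: 6 (2S)-5-hydroxy-7-methoxy-2-(4-methoxyphenyl)chroman-4-one
Conditions: N-[3,5-bis(trifluoromethyl)phenyl]-N'-[(9R)-6'-methoxycinchonan-9-yl]thiourea (quinidine-derived, 10 mol %), PhMe/CH2Cl2 4:1, 0 °C
Reagents that add atoms: none
Why: Chalcone-isomerase-type enantioselective intramolecular oxa-Michael addition in which the quinuclidine nitrogen deprotonates the non-chelated ortho-OH while the thiourea and the internal 6'-OH···O=C hydrogen bond activate the s-cis enone, so that the phenoxide closes ring C on the Si face of C-beta and sets (2S), and because the two ortho-OH groups are equivalent by rotation only one flavanone can form.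

Step 3
Reactants: 6 (2S)-5-hydroxy-7-methoxy-2-(4-methoxyphenyl)chroman-4-one; 7 prenol (3-methylbut-2-en-1-ol)
Product: 8 (2S)-7-methoxy-2-(4-methoxyphenyl)-5-[(3-methylbut-2-en-1-yl)oxy]chroman-4-one
Conditions: 7 (1.5 equiv), PPh3, DIAD, THF, 0 °C → rt
Reagents that add atoms: prenol 7, CC(C)=CCO
Why: Mitsunobu etherification alkylates the only free OH (the chelated 5-OH) by SN2 attack at the primary carbon of the activated prenol, and since no base strong enough to enolise C3 is present there is no retro-oxa-Michael opening and C2 stays (S).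

Step 4
Reactants: 8 (2S)-7-methoxy-2-(4-methoxyphenyl)-5-[(3-methylbut-2-en-1-yl)oxy]chroman-4-one
Product: 11 flowerine (2S)-5-hydroxy-7-methoxy-2-(4-methoxyphenyl)-8-(3-methylbut-2-en-1-yl)chroman-4-one, via ortho-dienone 9 (not isolated), via para-dienone 10 (not isolated)
Conditions: Eu(fod)3 (fod = 6,6,7,7,8,8,8-heptafluoro-2,2-dimethyloctane-3,5-dionate, 10 mol %), PhCl, 85 °C
Reagents that add atoms: none
Why: Lewis-acid-catalysed tandem aromatic Claisen/Cope rearrangement (para-Claisen) in which the first [3,3] shift can be productive only at C6 (C4a is blocked) and gives the 1,1-dimethylallyl dienone 9, steric compression against the 7-OMe drives the second [3,3] shift to C8 with the normal prenyl group restored in 10, tautomerisation re-aromatises ring A and frees the 5-OH, and C2 is not touched under these non-basic conditions.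

## Compound list
1 | 4-methoxy-6-methyl-2H-pyran-2-one | COC1=CC(=O)OC(C)=C1 | starting material
2 | methyl (E)-3-(4-methoxyphenyl)prop-2-enoate (methyl 4-methoxycinnamate) | COC(=O)/C=C/c1ccc(OC)cc1 | starting material
3 | 4-methoxy-6-[(3E)-4-(4-methoxyphenyl)-2-oxobut-3-en-1-yl]-2H-pyran-2-one | COC1=CC(=O)OC(CC(=O)/C=C/c2ccc(OC)cc2)=C1 | intermediate
4 | methyl (2E,8E)-3-methoxy-9-(4-methoxyphenyl)-5,7-dioxonona-2,8-dienoate | COC(=O)/C=C(OC)\CC(=O)CC(=O)/C=C/c1ccc(OC)cc1 | intermediate
5 | (E)-1-(2,6-dihydroxy-4-methoxyphenyl)-3-(4-methoxyphenyl)prop-2-en-1-one | COc1ccc(/C=C/C(=O)c2c(O)cc(OC)cc2O)cc1 | intermediate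
6 | (2S)-5-hydroxy-7-methoxy-2-(4-methoxyphenyl)chroman-4-one | COc1ccc([C@@H]2CC(=O)c3c(O)cc(OC)cc3O2)cc1 | intermediate
7 | 3-methylbut-2-en-1-ol (prenol) | CC(C)=CCO | starting material
8 | (2S)-7-methoxy-2-(4-methoxyphenyl)-5-[(3-methylbut-2-en-1-yl)oxy]chroman-4-one | COc1ccc([C@@H]2CC(=O)c3c(OCC=C(C)C)cc(OC)cc3O2)cc1 | intermediate
9 | (2S)-7-methoxy-2-(4-methoxyphenyl)-6-(2-methylbut-3-en-2-yl)-2,3-dihydrochromene-4,5(6H)-dione (both C6 epimers) | COc1ccc([C@@H]2CC(=O)C3=C(O2)C=C(OC)C(C(C)(C)C=C)C3=O)cc1 | intermediate
10 | (2S)-7-methoxy-2-(4-methoxyphenyl)-8-(3-methylbut-2-en-1-yl)-2,3-dihydrochromene-4,5(8H)-dione (both C8 epimers) | COc1ccc([C@@H]2CC(=O)C3=C(O2)C(CC=C(C)C)C(OC)=CC3=O)cc1 | intermediate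
11 | flowerine, (2S)-5-hydroxy-7-methoxy-2-(4-methoxyphenyl)-8-(3-methylbut-2-en-1-yl)chroman-4-one | COc1ccc([C@@H]2CC(=O)c3c(O)cc(OC)c(CC=C(C)C)c3O2)cc1 | target

## Step count and risks
Total step count: 4. Longest linear sequence: 4 (1 → 5 → 6 → 8 → 11).

**Step 1 is the most likely to fail.**
- The pyrone carbanion or the amide base may add 1,4 to the cinnamate.
- Ester 4 may close in the aldol mode (chain C2 onto C7, stilbene-carboxylate type) instead of the Claisen mode.
- The fallback takes the enone out of the polyketide stage.
- It sets out from 1. The same carbanion is acylated with N-methoxy-N-methylacetamide to give 4-methoxy-6-(2-oxopropyl)-2H-pyran-2-one F1.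
- Mg(OMe)2 in refluxing MeOH opens this to methyl (2E)-3-methoxy-5,7-dioxooct-2-enoate F2 and closes it to 2,6-dihydroxy-4-methoxyacetophenone F3.
- A Claisen–Schmidt condensation of this ketone with 4-methoxybenzaldehyde (KOH, aqueous EtOH, rt, cold acid quench) comes back to the route at 5.

**Step 2 is the second risk.**
- The electron-rich enone may turn over slowly, and uncatalysed closure of the dihydroxychalcone may lower the ee.
- Any racemic flavanone carried over from step 1 must be removed from 5 first.
- The fallback replaces asymmetric catalysis by resolution.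
- It sets out from 5. NaOAc in refluxing EtOH gives racemic 5-hydroxy-7,4'-dimethoxyflavanone F4.
- Mitsunobu etherification with 7 gives racemic 5-O-prenyl-7,4'-dimethoxyflavanone F5.
- Kinetic resolution follows by asymmetric transfer hydrogenation (RuCl(p-cymene)[(R,R)-TsDPEN], HCO2H/Et3N, EtOAc, stopped near 52–55 % conversion).
- This reduces the matched (2R) enantiomer to (2R,4R)-cis-5-O-prenyl-7,4'-dimethoxyflavan-4-ol F6 and leaves the (2S) ketone, which comes back to the route at 8.

**Step 4 is the third risk.**
- Dienone 9 may tautomerise to the 6-(1,1-dimethylallyl) phenol before the Cope shift.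
- Lewis-acid-assisted opening of the p-anisyl benzylic C–O bond may erode the ee. The ee of 11 is checked and raised by recrystallisation.
- The fallback is an intermolecular electrophilic prenylation in the manner of an aromatic prenyltransferase.
- It sets out from 6. 2-Methylbut-3-en-2-ol and BF3·OEt2 in dioxane at rt place the dimethylallyl cation on C8 and on C6.
- The C6 isomer cyclises onto the 5-OH to a chroman and is removed by chromatography.
- The C8 product has no neighbouring OH and is the target itself. This way skips 8 and comes back at 11 (new compounds on this way: none F0).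

## Further compounds
F1 | step 1 | 4-methoxy-6-(2-oxopropyl)-2H-pyran-2-one | COC1=CC(=O)OC(CC(C)=O)=C1
F2 | step 1 | methyl (2E)-3-methoxy-5,7-dioxooct-2-enoate | COC(=O)/C=C(OC)\CC(=O)CC(C)=O
F3 | step 1 | 2,6-dihydroxy-4-methoxyacetophenone | CC(=O)c1c(O)cc(OC)cc1O
F4 | step 2 | racemic 5-hydroxy-7,4'-dimethoxyflavanone | COc1ccc(C2CC(=O)c3c(O)cc(OC)cc3O2)cc1
F5 | step 2 | racemic 5-O-prenyl-7,4'-dimethoxyflavanone | COc1ccc(C2CC(=O)c3c(OCC=C(C)C)cc(OC)cc3O2)cc1
F6 | step 2 | (2R,4R)-cis-5-O-prenyl-7,4'-dimethoxyflavan-4-ol | COc1ccc([C@H]2C[C@@H](O)c3c(OCC=C(C)C)cc(OC)cc3O2)cc1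
F0 | step 4 | none | none
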